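**Plan**
- Retrosynthesis: remove the aldehyde oxygen (16 ⇒ isopropenyl compound 15), the side-chain ester and its carbinol (⇒ aryl methyl ketone 12), the alkene (⇒ tertiary carbinol 11) and the C3 ester (⇒ cis-diol 9); then cut the dihydrofuran ring of 9 at O1–C2 and C3a–C3.
- Enabling feature: C3 is a benzylic carbinol and C2 carries O1 next to a branched carbon that can hold oxygen, so C3–C2–C(branch) is a latent α,β-epoxy aldehyde; O1 and the ortho carbon C3a of the benzene ring are the matching C,O-bisnucleophile.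
- Forward: the benzene ring is bought (3-bromo-4-hydroxyacetophenone); the five-membered oxygen ring is closed in one pot by aryllithium addition to (2S)-3,3-dimethyloxirane-2-carbaldehyde and 5-exo opening of the epoxide by the phenoxide; the side chains are adjusted afterwards.
- Stereochemistry: C2 comes from the Sharpless epoxide (inverted on closure); C3 is set cis by Felkin–Anh induction and inverted to trans in the Mitsunobu esterification; the side-chain carbinol comes from Noyori transfer hydrogenation.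

Key step: step 4

Remark: positions are numbered as in 2,3-dihydro-1-benzofuran (O1, C2, C3, C3a, C4–C7, C7a); the aryl addition of step 4 is assumed to follow the Felkin–Anh (anti) sense usual for α,β-epoxy aldehydes.

**Step 1**
Reactants: 1 1-(3-bromo-4-hydroxyphenyl)ethan-1-one
Product: 2 2-bromo-4-(2-methyl-1,3-dioxolan-2-yl)phenol
Conditions: ethylene glycol, p-TsOH·H2O (cat.), toluene, Dean–Stark, reflux
Reagents that add atoms: ethylene glycol, OCCO
Why: acid-catalysed ketalisation with azeotropic removal of water masks the ketone against the organolithium of step 4 and restores an electron-rich phenol; no stereocentre is formed.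

**Step 2**
Reactants: 3 3-methylbut-2-en-1-ol
Product: 4 [(2R)-3,3-dimethyloxiran-2-yl]methanol
Conditions: Ti(OiPr)4 (cat.), D-(−)-diisopropyl tartrate (cat.), t-BuOOH, 4 Å molecular sieves, CH2Cl2, −20 °C
Reagents that add atoms: tert-butyl hydroperoxide, CC(C)(C)OO
Why: Sharpless asymmetric epoxidation of a primary allylic alcohol; the D-tartrate ligand should deliver oxygen to the alkene face that gives the (2R) epoxy alcohol (the L-tartrate gives 2S in this substrate class).

**Step 3**
Reactants: 4 [(2R)-3,3-dimethyloxiran-2-yl]methanol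
Product: 5 (2S)-3,3-dimethyloxirane-2-carbaldehyde
Conditions: Dess–Martin periodinane, pyridine, CH2Cl2, 0 °C to rt; used as a solution
Reagents that add atoms: none
Why: Dess–Martin oxidation of the primary alcohol under buffered conditions; the epoxide carbon is not enolisable, so its configuration is kept (the descriptor changes from R to S only through the CIP priorities).

**Step 4**
Reactants: 2 2-bromo-4-(2-methyl-1,3-dioxolan-2-yl)phenol; 5 (2S)-3,3-dimethyloxirane-2-carbaldehyde
Product: 9 1-[(2S,3R)-3-hydroxy-2-(2-hydroxypropan-2-yl)-2,3-dihydro-1-benzofuran-5-yl]ethan-1-one, via dilithio phenoxide 6 (not isolated), via anti epoxy alkoxide 7 (not isolated), via dioxolane cis-diol 8 (not isolated)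
Conditions: t-BuLi (3.0 equiv), THF, −78 °C; then 5, −78 °C; then MeOH, 50 °C; then 1 M aq. HCl, rt
Reagents that add atoms: water, O
Why: Bromine–lithium exchange on the lithium phenoxide of 2 gives the C,O-dianion 6, whose aryl carbon adds to the aldehyde of 5 (C3a–C3); the phenoxide then opens the neighbouring epoxide at its secondary carbon by intramolecular SN2 attack (O1–C2), and dilute acid finally unmasks the acetyl group. The closest known reaction types are the addition of aryllithiums to α,β-epoxy aldehydes and the base-mediated cyclisation of ortho-(epoxyalkyl)phenols to 2-(2-hydroxypropan-2-yl)-2,3-dihydrobenzofurans. The dihydrofuran ring closes in the 5-exo-tet mode. C2 is controlled by the Sharpless-derived epoxide carbon, which is inverted in the SN2 opening (2S in 9); C3 is controlled by Felkin–Anh 1,2-induction from the same centre, the aryl group entering anti to the epoxide C–O bond, which should give the anti adduct 7 and hence the cis (3R) carbinol. The step needs facial selectivity in the addition (helped by the cis-methyl group of the epoxide beside the carbonyl), 5-exo instead of 6-endo opening (secured by the basic, non-ionising medium and the less substituted epoxide carbon) and chemoselectivity for the aldehyde (secured by the dioxolane and by completing the exchange before 5 is added).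

**Step 5**
Reactants: 9 1-[(2S,3R)-3-hydroxy-2-(2-hydroxypropan-2-yl)-2,3-dihydro-1-benzofuran-5-yl]ethan-1-one; 10 3-methylbutanoic acid
Product: 11 (2S,3S)-5-acetyl-2-(2-hydroxypropan-2-yl)-2,3-dihydro-1-benzofuran-3-yl 3-methylbutanoate
Conditions: PPh3, DIAD, toluene, 0 °C to rt
Reagents that add atoms: none
Why: Mitsunobu esterification activates only the secondary C3 hydroxyl (the tertiary one is inert) and the carboxylate displaces it with SN2 inversion from the face free of the C2 substituent, so the cis (3R) carbinol should become the trans (3S) ester while the acetyl group para to O1 disfavours ionisation at C3.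

**Step 6**
Reactants: 11 (2S,3S)-5-acetyl-2-(2-hydroxypropan-2-yl)-2,3-dihydro-1-benzofuran-3-yl 3-methylbutanoate
Product: 12 (2R,3S)-5-acetyl-2-(prop-1-en-2-yl)-2,3-dihydro-1-benzofuran-3-yl 3-methylbutanoate
Conditions: Burgess reagent (methyl N-(triethylammoniosulfonyl)carbamate), toluene, 50 °C
Reagents that add atoms: none
Why: Burgess dehydration of the tertiary carbinol by syn elimination of its sulfamate ester should take one of the six methyl hydrogens in preference to the single hindered C2–H and give the isopropenyl group under neutral conditions; C2 is untouched (its descriptor changes from S to R only through the CIP priorities).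

**Step 7**
Reactants: 12 (2R,3S)-5-acetyl-2-(prop-1-en-2-yl)-2,3-dihydro-1-benzofuran-3-yl 3-methylbutanoate
Product: 13 (2R,3S)-5-[(1R)-1-hydroxyethyl]-2-(prop-1-en-2-yl)-2,3-dihydro-1-benzofuran-3-yl 3-methylbutanoate
Conditions: RuCl(p-cymene)[(R,R)-TsDPEN] (cat.), HCO2H/Et3N (5:2), 30 °C
Reagents that add atoms: none
Why: Noyori asymmetric transfer hydrogenation of the aryl methyl ketone; the (R,R) ligand should set the (1R) carbinol by catalyst control, as for acetophenones, and leaves the alkene and the ester untouched.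

**Step 8**
Reactants: 13 (2R,3S)-5-[(1R)-1-hydroxyethyl]-2-(prop-1-en-2-yl)-2,3-dihydro-1-benzofuran-3-yl 3-methylbutanoate; 14 3-methylbutanoic anhydride
Product: 15 (1R)-1-[(2R,3S)-3-[(3-methylbutanoyl)oxy]-2-(prop-1-en-2-yl)-2,3-dihydro-1-benzofuran-5-yl]ethyl 3-methylbutanoate
Conditions: Et3N, DMAP (cat.), CH2Cl2, 0 °C
Reagents that add atoms: none
Why: DMAP-catalysed acylation of the secondary alcohol proceeds at oxygen with retention, and the chloride-free, basic medium avoids ionisation of the electron-rich benzylic position.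

**Step 9**
Reactants: 15 (1R)-1-[(2R,3S)-3-[(3-methylbutanoyl)oxy]-2-(prop-1-en-2-yl)-2,3-dihydro-1-benzofuran-5-yl]ethyl 3-methylbutanoate
Product: 16 (1R)-1-[(2R,3S)-3-[(3-methylbutanoyl)oxy]-2-(3-oxoprop-1-en-2-yl)-2,3-dihydro-1-benzofuran-5-yl]ethyl 3-methylbutanoate
Conditions: SeO2 (2 equiv), 1,4-dioxane, 70 °C
Reagents that add atoms: selenium dioxide, O=[Se]=O
Why: Riley allylic oxidation (ene reaction at the terminal CH2, then [2,3]-sigmatropic shift) should functionalise the methyl group rather than the C2 methine, following the CH2 > CH3 > CH order for 1,1-disubstituted alkenes, and the allylic alcohol is oxidised on to the conjugated aldehyde without touching a stereocentre.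

**Compound list**
1 | 1-(3-bromo-4-hydroxyphenyl)ethan-1-one | CC(=O)c1ccc(O)c(Br)c1 | starting material
2 | 2-bromo-4-(2-methyl-1,3-dioxolan-2-yl)phenol | CC1(OCCO1)c1ccc(O)c(Br)c1 | intermediate
3 | 3-methylbut-2-en-1-ol | CC(C)=CCO | starting material
4 | [(2R)-3,3-dimethyloxiran-2-yl]methanol | CC1(C)O[C@@H]1CO | intermediate
5 | (2S)-3,3-dimethyloxirane-2-carbaldehyde | CC1(C)O[C@@H]1C=O | intermediate
6 | lithium 2-lithio-4-(2-methyl-1,3-dioxolan-2-yl)phenolate | [Li]Oc1ccc(cc1[Li])C1(C)OCCO1 | intermediate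
7 | dilithium 2-[(R)-[(2R)-3,3-dimethyloxiran-2-yl](oxido)methyl]-4-(2-methyl-1,3-dioxolan-2-yl)phenolate | CC1(C)O[C@@H]1[C@H](O[Li])c1cc(ccc1O[Li])C1(C)OCCO1 | intermediate
8 | (2S,3R)-2-(2-hydroxypropan-2-yl)-5-(2-methyl-1,3-dioxolan-2-yl)-2,3-dihydro-1-benzofuran-3-ol | CC(C)(O)[C@H]1Oc2ccc(C3(C)OCCO3)cc2[C@H]1O | intermediate
9 | 1-[(2S,3R)-3-hydroxy-2-(2-hydroxypropan-2-yl)-2,3-dihydro-1-benzofuran-5-yl]ethan-1-one | CC(C)(O)[C@H]1Oc2ccc(C(C)=O)cc2[C@H]1O | intermediate
10 | 3-methylbutanoic acid | CC(C)CC(=O)O | starting material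
11 | (2S,3S)-5-acetyl-2-(2-hydroxypropan-2-yl)-2,3-dihydro-1-benzofuran-3-yl 3-methylbutanoate | CC(C)(O)[C@H]1Oc2ccc(C(C)=O)cc2[C@@H]1OC(=O)CC(C)C | intermediate
12 | (2R,3S)-5-acetyl-2-(prop-1-en-2-yl)-2,3-dihydro-1-benzofuran-3-yl 3-methylbutanoate | C=C(C)[C@H]1Oc2ccc(C(C)=O)cc2[C@@H]1OC(=O)CC(C)C | intermediate
13 | (2R,3S)-5-[(1R)-1-hydroxyethyl]-2-(prop-1-en-2-yl)-2,3-dihydro-1-benzofuran-3-yl 3-methylbutanoate | C=C(C)[C@H]1Oc2ccc([C@@H](C)O)cc2[C@@H]1OC(=O)CC(C)C | intermediate
14 | 3-methylbutanoic anhydride | CC(C)CC(=O)OC(=O)CC(C)C | starting material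
15 | (1R)-1-[(2R,3S)-3-[(3-methylbutanoyl)oxy]-2-(prop-1-en-2-yl)-2,3-dihydro-1-benzofuran-5-yl]ethyl 3-methylbutanoate | C=C(C)[C@H]1Oc2ccc([C@@H](C)OC(=O)CC(C)C)cc2[C@@H]1OC(=O)CC(C)C | intermediate
16 | (1R)-1-[(2R,3S)-3-[(3-methylbutanoyl)oxy]-2-(3-oxoprop-1-en-2-yl)-2,3-dihydro-1-benzofuran-5-yl]ethyl 3-methylbutanoate | C=C(C=O)[C@H]1Oc2ccc([C@@H](C)OC(=O)CC(C)C)cc2[C@@H]1OC(=O)CC(C)C | target

**Totals**
Total step count: 9. Longest linear sequence: 8 steps (steps 2 to 9, from 3-methylbut-2-en-1-ol).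

**Steps most likely to fail**

Step 4. The aryl addition may show poor facial selectivity, or the one-pot closure may be diverted by attack at the tertiary epoxide carbon or by side reactions of the dianion. The fallback separates the two bond formations on a protected phenol; it sets out from 2 and 5 and returns at 9. O-Allylation of 2 (allyl bromide, K2CO3, acetone) should give 2-[3-bromo-4-(prop-2-en-1-yloxy)phenyl]-2-methyl-1,3-dioxolane F1. Bromine–lithium exchange (t-BuLi, THF, −78 °C) and addition to 5 should give (R)-[(2R)-3,3-dimethyloxiran-2-yl][5-(2-methyl-1,3-dioxolan-2-yl)-2-(prop-2-en-1-yloxy)phenyl]methanol F2, from which the minor syn epimer is removed by chromatography. Pd(PPh3)4 with morpholine then frees 2-[(R)-[(2R)-3,3-dimethyloxiran-2-yl](hydroxy)methyl]-4-(2-methyl-1,3-dioxolan-2-yl)phenol F3. K2CO3 in MeOH at 40 °C closes the ring to 8, and 1 M aq. HCl returns 9.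

Step 5. The activated C3 oxygen may be lost by elimination toward the aromatic benzofuran, or C3 may ionise with loss of inversion. The fallback moves the inversion ahead of ring closure, where no aromatising elimination exists; it sets out from 2 and 5 by way of F1 and F2 and returns at 11.
- Mitsunobu reaction of F2 with 10 (PPh3, DIAD, toluene) should give the inverted ester (S)-[(2R)-3,3-dimethyloxiran-2-yl][5-(2-methyl-1,3-dioxolan-2-yl)-2-(prop-2-en-1-yloxy)phenyl]methyl 3-methylbutanoate F4.
- An ortho-hydroxybenzyl ester would fragment to a quinone methide once the phenol is free, so the ester is removed (K2CO3, MeOH) to give (S)-[(2R)-3,3-dimethyloxiran-2-yl][5-(2-methyl-1,3-dioxolan-2-yl)-2-(prop-2-en-1-yloxy)phenyl]methanol F5.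
- Deallylation (Pd(PPh3)4, morpholine) should give 2-[(S)-[(2R)-3,3-dimethyloxiran-2-yl](hydroxy)methyl]-4-(2-methyl-1,3-dioxolan-2-yl)phenol F6.
- Closure (K2CO3, MeOH, 40 °C) should give (2S,3S)-2-(2-hydroxypropan-2-yl)-5-(2-methyl-1,3-dioxolan-2-yl)-2,3-dihydro-1-benzofuran-3-ol F7, and 1 M aq. HCl should give 1-[(2S,3S)-3-hydroxy-2-(2-hydroxypropan-2-yl)-2,3-dihydro-1-benzofuran-5-yl]ethan-1-one F8.
- Acylation of the secondary hydroxyl of F8 with 14 (Et3N, DMAP) gives 11 with retention.

Step 9. The oxidation may overrun, stall at the allylic alcohol, or cause thermal loss of the C3 ester by elimination. The fallback sets out from 15 and returns at 16. A Schenck ene reaction with singlet oxygen (O2, tetraphenylporphyrin, visible light, CH2Cl2, 0 °C) should give (1R)-1-[(2R,3S)-2-(3-hydroperoxyprop-1-en-2-yl)-3-[(3-methylbutanoyl)oxy]-2,3-dihydro-1-benzofuran-5-yl]ethyl 3-methylbutanoate F9. Acetic anhydride and pyridine then dehydrate this hydroperoxide (Kornblum–DeLaMare-type) to 16.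

**Further compounds**
F1 | step 4 | 2-[3-bromo-4-(prop-2-en-1-yloxy)phenyl]-2-methyl-1,3-dioxolane | C=CCOc1ccc(cc1Br)C1(C)OCCO1
F2 | step 4 | (R)-[(2R)-3,3-dimethyloxiran-2-yl][5-(2-methyl-1,3-dioxolan-2-yl)-2-(prop-2-en-1-yloxy)phenyl]methanol | CC1(C)O[C@@H]1[C@H](O)c1cc(ccc1OCC=C)C1(C)OCCO1
F3 | step 4 | 2-[(R)-[(2R)-3,3-dimethyloxiran-2-yl](hydroxy)methyl]-4-(2-methyl-1,3-dioxolan-2-yl)phenol | CC1(C)O[C@@H]1[C@H](O)c1cc(ccc1O)C1(C)OCCO1
F4 | step 5 | (S)-[(2R)-3,3-dimethyloxiran-2-yl][5-(2-methyl-1,3-dioxolan-2-yl)-2-(prop-2-en-1-yloxy)phenyl]methyl 3-methylbutanoate | CC1(C)O[C@@H]1[C@@H](OC(=O)CC(C)C)c1cc(ccc1OCC=C)C1(C)OCCO1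
F5 | step 5 | (S)-[(2R)-3,3-dimethyloxiran-2-yl][5-(2-methyl-1,3-dioxolan-2-yl)-2-(prop-2-en-1-yloxy)phenyl]methanol | CC1(C)O[C@@H]1[C@@H](O)c1cc(ccc1OCC=C)C1(C)OCCO1
F6 | step 5 | 2-[(S)-[(2R)-3,3-dimethyloxiran-2-yl](hydroxy)methyl]-4-(2-methyl-1,3-dioxolan-2-yl)phenol | CC1(C)O[C@@H]1[C@@H](O)c1cc(ccc1O)C1(C)OCCO1
F7 | step 5 | (2S,3S)-2-(2-hydroxypropan-2-yl)-5-(2-methyl-1,3-dioxolan-2-yl)-2,3-dihydro-1-benzofuran-3-ol | CC(C)(O)[C@H]1Oc2ccc(C3(C)OCCO3)cc2[C@@H]1O
F8 | step 5 | 1-[(2S,3S)-3-hydroxy-2-(2-hydroxypropan-2-yl)-2,3-dihydro-1-benzofuran-5-yl]ethan-1-one | CC(C)(O)[C@H]1Oc2ccc(C(C)=O)cc2[C@@H]1O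
F9 | step 9 | (1R)-1-[(2R,3S)-2-(3-hydroperoxyprop-1-en-2-yl)-3-[(3-methylbutanoyl)oxy]-2,3-dihydro-1-benzofuran-5-yl]ethyl 3-methylbutanoate | OOCC(=C)[C@H]1Oc2ccc([C@@H](C)OC(=O)CC(C)C)cc2[C@@H]1OC(=O)CC(C)C
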